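**Retrosynthetic overview**
1. Rings are lettered A–G from left to right in the target SMILES. D is the pentaoxygenated ring: D-1 bears O–ring C, D-2 is CH, D-3 to D-5 bear OH, D-6 bears O–ring E. The last step is global O-demethylation of a hexadecamethyl ether.
2. Every ether link except D–O–E comes from a phenol + haloarene C–O coupling followed by ArCHO → ArOH. Growth runs outwards in both directions from a ring D–E core: C and F together, then B and G together, then A.
3. Ring D is the only ring that is built. A 4-(1-methoxyvinyl)cyclobutenone undergoes 4π opening and 6π closure (bond D-1–D-2) to a phenol in which only O-1 is free.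
4. Key C–C bond D-3–D-4: 1-methoxyvinyllithium (a masked acetyl anion) attacks one carbonyl of a mixed aryl methyl squarate, joining two carbonyl-level carbons. Ring E already sits on a squarate oxygen, so D–O–E needs no coupling.
5. The mixed squarate comes from squaric acid, MeOH and 2,6-dimethoxyhydroquinone. Ring order: the four-membered squarate ring, then ring D. Rings A, B, C, E, F and G are bought as benzene rings.

Assumption: the SMILES contains no stereocentre and no configurationally stable axis, so the target is achiral and its constitution alone defines the compound asked for.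
Wording: in rings A–C and E–G the "flanked" position lies between two OMe groups and the "open" position lies between two CH groups.

**Step 1**
Reactants: 1 squaric acid (3,4-dihydroxycyclobut-3-ene-1,2-dione)
Product: 2 3,4-dichlorocyclobut-3-ene-1,2-dione
Conditions: (COCl)2 (2.2 equiv), DMF (cat.), CH2Cl2, 40 °C, 4 h
Reagents that add atoms: oxalyl chloride, O=C(Cl)C(=O)Cl
Why: Vilsmeier-type chlorodehydroxylation of the vinylogous diacid (acid chloride formation) is the standard entry to squaryl dichloride and is driven by gas evolution.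

**Step 2**
Reactants: 2 3,4-dichlorocyclobut-3-ene-1,2-dione; 3 2,6-dimethoxyhydroquinone (2,6-dimethoxybenzene-1,4-diol)
Product: 6 3-[4-(tert-butyldimethylsilyloxy)-3,5-dimethoxyphenoxy]-4-methoxycyclobut-3-ene-1,2-dione, via 3-chloro-4-methoxycyclobutenedione 4 (not isolated), via aryl methyl squarate phenol 5 (not isolated)
Conditions: MeOH (1.0 equiv), CH2Cl2, 0 °C to rt, then evaporate; 3, NaH (1.0 equiv), THF, −40 to 0 °C, Ar; then TBSOTf, 2,6-lutidine, 0 °C
Reagents that add atoms: methanol, CO; tert-butyldimethylsilyl triflate, CC(C)(C)[Si](C)(C)OS(=O)(=O)C(F)(F)F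
Why: Sequential vinylogous acyl substitution (addition–elimination) works because the first methoxy group deactivates the second chloride so that mono-exchange stops at 4, the remaining chloride is taken by the more acidic and unhindered open phenoxide of 3, and the flanked OH that stays free is then silylated.

**Step 3 (key step)**
Reactants: 6 silyl-protected aryl methyl squarate; 7 methyl vinyl ether
Product: 10 (±)-2-[4-(tert-butyldimethylsilyloxy)-3,5-dimethoxyphenoxy]-3,4-dimethoxy-4-(1-methoxyvinyl)cyclobut-2-en-1-one, via 1-methoxyvinyllithium 8 (not isolated), via lithium alkoxide adduct 9 (not isolated)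
Conditions: 7 (3 equiv), t-BuLi (1.2 equiv), THF, −78 to 0 °C; cannulate into 6, THF, −78 °C, 30 min; MeOTf (2 equiv), −78 to 0 °C; aq NaHCO3
Reagents that add atoms: methyl triflate, COS(=O)(=O)C(F)(F)F
Why: Proposed new method: 1-methoxyvinyllithium, a masked acetyl anion, should add 1,2 to the squarate carbonyl that is vinylogous to the weakly donating aryloxy group and sits next to the small OMe (the other C=O is a vinylogous methyl ester and is shielded by the aryl ether), so two carbonyl-level carbons are joined as D-3–D-4 and the alkoxide is capped in situ by MeOTf; the closest known reaction type is the site-selective addition of organolithiums to unsymmetrical cyclobutenediones that precedes Moore ring expansions, and the new quaternary stereocentre forms as a racemate that is erased in step 4.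

**Step 4**
Reactants: 10 (±)-4-(1-methoxyvinyl)cyclobutenone
Product: 13 2-[4-(tert-butyldimethylsilyloxy)-3,5-dimethoxyphenoxy]-3,4,5-trimethoxyphenol (ring D–E phenol), via (Z)-dienylketene 11 (not isolated), via cyclohexa-2,4-dienone 12 (not isolated)
Conditions: toluene (0.02 M), 110 °C, 2 h, Ar
Reagents that add atoms: none
Why: In this Moore rearrangement the conrotatory 4π opening turns the C-4 methoxy donor outwards and the methoxyvinyl arm inwards, the (Z)-dienylketene closes by 6π electrocyclisation (bond D-1–D-2), and tautomerisation gives the phenol, which removes the stereocentre and leaves O-1 as the only free oxygen of ring D.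

**Step 5**
Reactants: 13 ring D–E phenol; 14 4-bromo-3,5-dimethoxybenzaldehyde; 15 4-bromo-2,6-dimethoxybenzaldehyde
Product: 18 ring C–D–E–F dialdehyde 4-{2-[4-(4-formyl-3,5-dimethoxyphenoxy)-3,5-dimethoxyphenoxy]-3,4,5-trimethoxyphenoxy}-3,5-dimethoxybenzaldehyde, via ring D–E diol 16 (not isolated), via ring C–D–E aldehyde phenol 17 (not isolated)
Conditions: CsF (1.2 equiv), K3PO4 (3 equiv), CuI (20 mol%), picolinic acid (40 mol%), DMSO, Ar; 14 (1.1 equiv), 90 °C; then 15 (1.3 equiv), 100 °C
Reagents that add atoms: none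
Why: In this Ullmann-type C–O coupling under monovalent copper catalysis fluoride first frees the ring E phenol, the doubly ortho-substituted bromide 14 can only engage the D-1 phenoxide (coupling at the flanked ring E phenoxide would need a tetra-ortho-substituted ether), and the unhindered para-formyl bromide 15 added afterwards takes the remaining flanked phenoxide.

**Step 6**
Reactants: 18 ring C–D–E–F dialdehyde
Product: 20 ring C–D–E–F diol 4-{2-[4-(4-hydroxy-3,5-dimethoxyphenoxy)-3,5-dimethoxyphenoxy]-3,4,5-trimethoxyphenoxy}-3,5-dimethoxyphenol, via bis(formate) 19 (not isolated)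
Conditions: mCPBA (3.5 equiv), CH2Cl2, 0 to 40 °C; aq Na2S2O3 wash; K2CO3 (cat.), MeOH–THF, 0 °C, Ar
Reagents that add atoms: mCPBA, O=C(OO)c1cccc(Cl)c1
Why: In this double Baeyer–Villiger oxidation aryl migration is favoured by the para-aryloxy group in ring C and by the two ortho-methoxy groups in ring F, and the resulting bis(formate) keeps both electron-rich phenols masked until the peracid is washed out and is then cleaved by base-catalysed methanolysis.

**Step 7**
Reactants: 20 ring C–D–E–F diol; 14 4-bromo-3,5-dimethoxybenzaldehyde; 21 5-iodo-1,2,3-trimethoxybenzene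
Product: 23 ring B–G hexamer aldehyde (22 arylated on the ring F oxygen by 3,4,5-trimethoxyphenyl), via ring B–F aldehyde phenol 22 (not isolated)
Conditions: K3PO4 (4 equiv), CuI (20 mol%), picolinic acid (40 mol%), DMSO, Ar; 14 (1.1 equiv), 90 °C; then 21 (1.5 equiv), 105 °C
Reagents that add atoms: none
Why: This Ullmann-type coupling uses the same steric gating as step 5, since hindered 14 reacts only at the open ring C phenoxide to add ring B, and the unhindered iodide 21, whose para-methoxy group is twisted out of conjugation, then arylates the flanked ring F phenoxide to add a fully capped ring G.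

**Step 8**
Reactants: 23 ring B–G hexamer aldehyde
Product: 25 ring B–G hexamer phenol (open OH on ring B), via hexamer formate 24 (not isolated)
Conditions: mCPBA (2 equiv), CH2Cl2, 0 to 40 °C; aq Na2S2O3 wash; K2CO3 (cat.), MeOH–THF, 0 °C
Reagents that add atoms: mCPBA, O=C(OO)c1cccc(Cl)c1
Why: Baeyer–Villiger oxidation of the 4-aryloxy-3,5-dimethoxybenzaldehyde followed by formate methanolysis turns CHO into OH, and no free phenol is present while the peracid acts.

**Step 9**
Reactants: 25 ring B–G hexamer phenol; 14 4-bromo-3,5-dimethoxybenzaldehyde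
Product: 26 ring A–G heptamer aldehyde (25 arylated on the ring B oxygen by 4-formyl-2,6-dimethoxyphenyl)
Conditions: 14 (1.3 equiv), CuI (20 mol%), picolinic acid (40 mol%), K3PO4, DMSO, 90 °C, Ar
Reagents that add atoms: none
Why: Ullmann-type C–O coupling of an unhindered electron-rich phenoxide with the para-formyl-activated bromide repeats the bond type already made in step 7.

**Step 10**
Reactants: 26 ring A–G heptamer aldehyde
Product: 28 hexadeca-O-methyl ether of the target (open OH of ring A free), via heptamer formate 27 (not isolated)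
Conditions: mCPBA (2 equiv), CH2Cl2, 0 to 40 °C; aq Na2S2O3 wash; K2CO3 (cat.), MeOH–THF, 0 °C
Reagents that add atoms: mCPBA, O=C(OO)c1cccc(Cl)c1
Why: Baeyer–Villiger oxidation and formate methanolysis install the last oxygen as the free 4-OH of ring A, which needs no protection before the final step.

**Step 11**
Reactants: 28 hexadeca-O-methyl ether
Product: 29 CNP0304148.0 (target)
Conditions: BBr3 (40 equiv), CH2Cl2, −78 °C to rt, 36 h, Ar; ice–water; Sephadex LH-20, degassed MeOH–H2O
Reagents that add atoms: none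
Why: In this Lewis-acid ether cleavage BBr3 binds each methoxy oxygen and bromide removes the methyl group by SN2 attack, while the diaryl ether C–O bonds offer no sp3 carbon and survive, so hydrolysis of the aryl borates releases the achiral heptadecaol.

**Compound list**
1 | squaric acid | O=C1C(=O)C(O)=C1O | starting material
2 | 3,4-dichlorocyclobut-3-ene-1,2-dione | O=C1C(=O)C(Cl)=C1Cl | intermediate
3 | 2,6-dimethoxyhydroquinone | COc1cc(O)cc(OC)c1O | starting material
4 | 3-chloro-4-methoxycyclobut-3-ene-1,2-dione | COC1=C(Cl)C(=O)C1=O | intermediate (not isolated)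
5 | 3-(4-hydroxy-3,5-dimethoxyphenoxy)-4-methoxycyclobut-3-ene-1,2-dione | COC1=C(Oc2cc(OC)c(O)c(OC)c2)C(=O)C1=O | intermediate (not isolated)
6 | 3-[4-(tert-butyldimethylsilyloxy)-3,5-dimethoxyphenoxy]-4-methoxycyclobut-3-ene-1,2-dione | COC1=C(Oc2cc(OC)c(O[Si](C)(C)C(C)(C)C)c(OC)c2)C(=O)C1=O | intermediate
7 | methyl vinyl ether | COC=C | starting material
8 | 1-methoxyvinyllithium | [Li]C(=C)OC | intermediate (not isolated)
9 | lithium alkoxide adduct (racemic) | [Li]OC1(C(=C)OC)C(OC)=C(Oc2cc(OC)c(O[Si](C)(C)C(C)(C)C)c(OC)c2)C1=O | intermediate (not isolated)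
10 | (±)-2-[4-(tert-butyldimethylsilyloxy)-3,5-dimethoxyphenoxy]-3,4-dimethoxy-4-(1-methoxyvinyl)cyclobut-2-en-1-one (racemate, no configuration drawn) | COC(=C)C1(OC)C(OC)=C(Oc2cc(OC)c(O[Si](C)(C)C(C)(C)C)c(OC)c2)C1=O | intermediate
11 | (Z)-dienylketene | COC(=C)/C(OC)=C(OC)\C(Oc1cc(OC)c(O[Si](C)(C)C(C)(C)C)c(OC)c1)=C=O | intermediate (not isolated)
12 | 2-aryloxy-3,4,5-trimethoxycyclohexa-2,4-dien-1-one | COC1=C(OC)C(OC)=C(Oc2cc(OC)c(O[Si](C)(C)C(C)(C)C)c(OC)c2)C(=O)C1 | intermediate (not isolated)
13 | 2-[4-(tert-butyldimethylsilyloxy)-3,5-dimethoxyphenoxy]-3,4,5-trimethoxyphenol | COc1cc(O)c(Oc2cc(OC)c(O[Si](C)(C)C(C)(C)C)c(OC)c2)c(OC)c1OC | intermediate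
14 | 4-bromo-3,5-dimethoxybenzaldehyde | COc1cc(C=O)cc(OC)c1Br | starting material
15 | 4-bromo-2,6-dimethoxybenzaldehyde | COc1cc(Br)cc(OC)c1C=O | starting material
16 | 2-(4-hydroxy-3,5-dimethoxyphenoxy)-3,4,5-trimethoxyphenol | COc1cc(O)c(Oc2cc(OC)c(O)c(OC)c2)c(OC)c1OC | intermediate (not isolated)
17 | 4-[2-(4-hydroxy-3,5-dimethoxyphenoxy)-3,4,5-trimethoxyphenoxy]-3,5-dimethoxybenzaldehyde | COc1cc(C=O)cc(OC)c1Oc1cc(OC)c(OC)c(OC)c1Oc1cc(OC)c(O)c(OC)c1 | intermediate (not isolated)
18 | ring C–D–E–F dialdehyde | COc1cc(C=O)cc(OC)c1Oc1cc(OC)c(OC)c(OC)c1Oc1cc(OC)c(Oc2cc(OC)c(C=O)c(OC)c2)c(OC)c1 | intermediate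
19 | ring C–D–E–F bis(formate) | COc1cc(OC=O)cc(OC)c1Oc1cc(OC)c(OC)c(OC)c1Oc1cc(OC)c(Oc2cc(OC)c(OC=O)c(OC)c2)c(OC)c1 | intermediate (not isolated)
20 | ring C–D–E–F diol | COc1cc(O)cc(OC)c1Oc1cc(OC)c(OC)c(OC)c1Oc1cc(OC)c(Oc2cc(OC)c(O)c(OC)c2)c(OC)c1 | intermediate
21 | 5-iodo-1,2,3-trimethoxybenzene | COc1cc(I)cc(OC)c1OC | starting material
22 | ring B–F aldehyde phenol | COc1cc(C=O)cc(OC)c1Oc1cc(OC)c(Oc2cc(OC)c(OC)c(OC)c2Oc2cc(OC)c(Oc3cc(OC)c(O)c(OC)c3)c(OC)c2)c(OC)c1 | intermediate (not isolated)
23 | ring B–G hexamer aldehyde | COc1cc(C=O)cc(OC)c1Oc1cc(OC)c(Oc2cc(OC)c(OC)c(OC)c2Oc2cc(OC)c(Oc3cc(OC)c(Oc4cc(OC)c(OC)c(OC)c4)c(OC)c3)c(OC)c2)c(OC)c1 | intermediate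
24 | ring B–G hexamer formate | COc1cc(OC=O)cc(OC)c1Oc1cc(OC)c(Oc2cc(OC)c(OC)c(OC)c2Oc2cc(OC)c(Oc3cc(OC)c(Oc4cc(OC)c(OC)c(OC)c4)c(OC)c3)c(OC)c2)c(OC)c1 | intermediate (not isolated)
25 | ring B–G hexamer phenol | COc1cc(O)cc(OC)c1Oc1cc(OC)c(Oc2cc(OC)c(OC)c(OC)c2Oc2cc(OC)c(Oc3cc(OC)c(Oc4cc(OC)c(OC)c(OC)c4)c(OC)c3)c(OC)c2)c(OC)c1 | intermediate
26 | ring A–G heptamer aldehyde | COc1cc(C=O)cc(OC)c1Oc1cc(OC)c(Oc2cc(OC)c(Oc3cc(OC)c(OC)c(OC)c3Oc3cc(OC)c(Oc4cc(OC)c(Oc5cc(OC)c(OC)c(OC)c5)c(OC)c4)c(OC)c3)c(OC)c2)c(OC)c1 | intermediate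
27 | ring A–G heptamer formate | COc1cc(OC=O)cc(OC)c1Oc1cc(OC)c(Oc2cc(OC)c(Oc3cc(OC)c(OC)c(OC)c3Oc3cc(OC)c(Oc4cc(OC)c(Oc5cc(OC)c(OC)c(OC)c5)c(OC)c4)c(OC)c3)c(OC)c2)c(OC)c1 | intermediate (not isolated)
28 | hexadeca-O-methyl ether of the target (ring A 4-OH free) | COc1cc(O)cc(OC)c1Oc1cc(OC)c(Oc2cc(OC)c(Oc3cc(OC)c(OC)c(OC)c3Oc3cc(OC)c(Oc4cc(OC)c(Oc5cc(OC)c(OC)c(OC)c5)c(OC)c4)c(OC)c3)c(OC)c2)c(OC)c1 | intermediate
29 | CNP0304148.0 (achiral) | Oc1cc(O)c(Oc2cc(O)c(Oc3cc(O)c(Oc4cc(O)c(O)c(O)c4Oc4cc(O)c(Oc5cc(O)c(Oc6cc(O)c(O)c(O)c6)c(O)c5)c(O)c4)c(O)c3)c(O)c2)c(O)c1 | target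

**Totals**
Total step count: 11.
Longest linear sequence: 11 steps (1 → 2 → 6 → 10 → 13 → 18 → 20 → 23 → 25 → 26 → 28 → 29).

**Three steps most likely to fail**

Step 3. Attack at the wrong squarate carbonyl, or conjugate attack with loss of the aryloxide, would give the wrong ring D pattern. The fallback gives up the de novo ring and takes ring D from a purchased arene. It sets out from 3. The open OH of 3 is coupled (CuI, picolinic acid, K3PO4, DMSO, 80 °C, Ar) with commercial 2-bromo-3,4,5-trimethoxybenzaldehyde, whose bromide is activated by the ortho-formyl group, to give 2-(4-hydroxy-3,5-dimethoxyphenoxy)-3,4,5-trimethoxybenzaldehyde F1. Silylation (TBSOTf, 2,6-lutidine) gives 2-[4-(tert-butyldimethylsilyloxy)-3,5-dimethoxyphenoxy]-3,4,5-trimethoxybenzaldehyde F2. mCPBA converts it into 2-[4-(tert-butyldimethylsilyloxy)-3,5-dimethoxyphenoxy]-3,4,5-trimethoxyphenyl formate F3. KHCO3 in MeOH cleaves the formate, and the route is rejoined at 13.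

Step 5. The tri-ortho-substituted D-1–O–ring C ether may not form under copper catalysis. The fallback replaces the metal-catalysed coupling by metal-free arylation with a hypervalent iodine reagent, which tolerates crowded ethers. It sets out from 14 and 13. Halogen exchange on 14 (NaI, CuI, trans-N,N'-dimethylcyclohexane-1,2-diamine, dioxane, 110 °C) gives 4-iodo-3,5-dimethoxybenzaldehyde F4. Oxidation with mCPBA and TsOH·H2O in MeCN followed by 1,3,5-trimethoxybenzene gives (4-formyl-2,6-dimethoxyphenyl)(2,4,6-trimethoxyphenyl)iodonium tosylate F5. With 13 and KOt-Bu in toluene at 40 °C the more electron-poor formyl-bearing aryl group is transferred, giving the silyl-protected ring C–D–E aldehyde F6. CsF in DMSO then frees the ring E phenol, and the route is rejoined at 17, to which 15 is added as in step 5.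

Step 11. Sixteen cleavages may stall as insoluble borates form, and the free polyphenol is oxidation-prone on aqueous isolation. The fallback goes through an isolable, oxidation-proof persilyl ether instead of boron species. It sets out from 28. Iodotrimethylsilane (40 equiv, 1,2-dichloroethane, 60 °C, sealed, Ar) dealkylates every methoxy group by silyl-oxonium formation and iodide attack, and silylates the free OH, giving the heptadeca(trimethylsilyl) ether of the target F7. This ether is soluble, can be freed of volatiles and passed through a short plug under Ar. Neutral methanolysis (MeOH, rt) then releases the product with only volatile co-products, and the route is rejoined at 29.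

**Further compounds**
F1 | step 3 | 2-(4-hydroxy-3,5-dimethoxyphenoxy)-3,4,5-trimethoxybenzaldehyde | COc1cc(C=O)c(Oc2cc(OC)c(O)c(OC)c2)c(OC)c1OC
F2 | step 3 | 2-[4-(tert-butyldimethylsilyloxy)-3,5-dimethoxyphenoxy]-3,4,5-trimethoxybenzaldehyde | COc1cc(C=O)c(Oc2cc(OC)c(O[Si](C)(C)C(C)(C)C)c(OC)c2)c(OC)c1OC
F3 | step 3 | 2-[4-(tert-butyldimethylsilyloxy)-3,5-dimethoxyphenoxy]-3,4,5-trimethoxyphenyl formate | COc1cc(OC=O)c(Oc2cc(OC)c(O[Si](C)(C)C(C)(C)C)c(OC)c2)c(OC)c1OC
F4 | step 5 | 4-iodo-3,5-dimethoxybenzaldehyde | COc1cc(C=O)cc(OC)c1I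
F5 | step 5 | (4-formyl-2,6-dimethoxyphenyl)(2,4,6-trimethoxyphenyl)iodonium tosylate | COc1cc(OC)c([I+]c2c(OC)cc(C=O)cc2OC)c(OC)c1.Cc1ccc(S(=O)(=O)[O-])cc1
F6 | step 5 | silyl-protected ring C–D–E aldehyde | COc1cc(C=O)cc(OC)c1Oc1cc(OC)c(OC)c(OC)c1Oc1cc(OC)c(O[Si](C)(C)C(C)(C)C)c(OC)c1
F7 | step 11 | heptadeca(trimethylsilyl) ether of the target | C[Si](C)(C)Oc1cc(O[Si](C)(C)C)c(Oc2cc(O[Si](C)(C)C)c(Oc3cc(O[Si](C)(C)C)c(Oc4cc(O[Si](C)(C)C)c(O[Si](C)(C)C)c(O[Si](C)(C)C)c4Oc4cc(O[Si](C)(C)C)c(Oc5cc(O[Si](C)(C)C)c(Oc6cc(O[Si](C)(C)C)c(O[Si](C)(C)C)c(O[Si](C)(C)C)c6)c(O[Si](C)(C)C)c5)c(O[Si](C)(C)C)c4)c(O[Si](C)(C)C)c3)c(O[Si](C)(C)C)c2)c(O[Si](C)(C)C)c1
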